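## Retrosynthetic overview

1. In unit B (2S,3R,4R, primed atoms) the ether carbon C4' is bonded to C4a' of benzo ring A, which lies para to O7' and ortho to O1'. The last skeletal bond cut is therefore C4'–C4a'. This opens pyran ring C of unit B to an oxocarbenium ion C4'=O+ whose oxygen is already O4 of the finished all-cis unit A (2R,3R,4R).
2. The ion comes from a mixed methyl acetal, made by acetal exchange between the open-chain unit B dimethyl acetal and the C4 alcohol of unit A. No C–O bond of the C4–O–C4' bridge is ever broken at a stereocentre.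
3. Both units descend from one Evans syn glycolate aldol adduct, which fixes C3 and C3'. One Mitsunobu inversion with a pyrogallol-derived phenol gives the 2',3'-trans chain of unit B, and two inversions give the 2,3-cis chain of unit A.
4. Ring order: pyran ring C of unit A first (Parham cyclisation to the chroman-4-one, then hydride anti to the axial O3 sets C4), then pyran ring C of unit B in the key step, then fluoride and neutral deacetylation.

Key step: step 20

Abbreviations: TBS = tert-butyldimethylsilyl; TES = triethylsilyl; Tf = trifluoromethanesulfonyl; DIAD = diisopropyl azodicarboxylate; PPTS = pyridinium p-toluenesulfonate.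

Remark on the chemistry: only ring A of unit A carries acetates. The B-ring phenols are TBS ethers because they must survive Me3Al, i-Bu2AlH and t-BuLi. The O7'/O8' pair carries one cyclic di-tert-butylsilylene so that silyl migration in the free phenol is degenerate. CIP labels of untouched centres can switch when neighbours change rank, so the SMILES strings are decisive.

## Route

Step 1
Reactants: 1 4-hydroxybenzaldehyde
Product: 2 4-(TBSO)benzaldehyde
Conditions: TBSCl, imidazole, DMF, rt
Reagents that add atoms: tert-butyldimethylsilyl chloride, CC(C)(C)[Si](C)(C)Cl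
Why: Imidazole-promoted O-silylation of a phenol is routine, and the aryl TBS ether should survive the boron, aluminium and lithium reagents ahead yet fall to fluoride at the end.

Step 2
Reactants: 3 glycolic acid
Product: 4 tert-butyldimethylsilyl (TBSO)acetate
Conditions: TBSCl (2.2 equiv), imidazole (4.5 equiv), DMF, rt
Reagents that add atoms: tert-butyldimethylsilyl chloride, CC(C)(C)[Si](C)(C)Cl
Why: Exhaustive silylation masks the hydroxyl group and turns the acid into a silyl ester, the form from which an acid chloride can be made without free HCl.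

Step 3
Reactants: 4 tert-butyldimethylsilyl (TBSO)acetate; 5 (S)-4-benzyl-1,3-oxazolidin-2-one
Product: 7 (4S)-4-benzyl-3-[(TBSO)acetyl]-1,3-oxazolidin-2-one, via silyloxyacetyl chloride 6 (not isolated)
Conditions: (COCl)2, DMF (cat.), CH2Cl2, 0 °C → rt, concentrate; then 5, LiCl, Et3N, THF, 0 °C → rt
Reagents that add atoms: none
Why: Oxalyl chloride with catalytic DMF exchanges the silyl ester for the acid chloride under neutral conditions that spare the silyl ether, and LiCl/Et3N-mediated N-acylation of the oxazolidinone then gives the imide with the auxiliary stereocentre untouched.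

Step 4
Reactants: 7 (4S)-4-benzyl-3-[(TBSO)acetyl]-1,3-oxazolidin-2-one; 2 4-(TBSO)benzaldehyde
Product: 9 (4S)-4-benzyl-3-{(2S,3R)-2-(TBSO)-3-hydroxy-3-[4-(TBSO)phenyl]propanoyl}-1,3-oxazolidin-2-one (syn aldol adduct), via (Z)-dibutylboron enolate 8 (not isolated)
Conditions: n-Bu2BOTf, Et3N, CH2Cl2, −78 → 0 °C; 2, −78 → 0 °C; pH 7 buffer, MeOH, 30% H2O2, 0 °C
Reagents that add atoms: none
Why: Evans syn aldol reaction: the (Z)-boron enolate 8 adds through a Zimmerman–Traxler chair on the face remote from the benzyl group of the (S)-auxiliary, which sets the silyloxy carbon as S (future C3 and C3') and the carbinol carbon as R in a syn relation.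

Step 5
Reactants: 9 syn aldol adduct
Product: 10 (2S,3R)-2-(TBSO)-3-hydroxy-N-methoxy-N-methyl-3-[4-(TBSO)phenyl]propanamide
Conditions: Me3Al, MeNHOMe·HCl, CH2Cl2, −10 °C → rt; aq. potassium sodium tartrate
Reagents that add atoms: N,O-dimethylhydroxylamine hydrochloride, CNOC.Cl
Why: Weinreb transamidation with the aluminium amide formed in the flask is accelerated by the free β-hydroxyl group, releases the auxiliary for reuse and does not touch either stereocentre.

Step 6
Reactants: 10 syn hydroxy Weinreb amide
Product: 11 (2S,3R)-2-(TBSO)-3-hydroxy-3-[4-(TBSO)phenyl]propanal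
Conditions: i-Bu2AlH (2.5 equiv), THF, −78 °C; aq. potassium sodium tartrate
Reagents that add atoms: none
Why: Reduction of a Weinreb amide stops at the chelated tetrahedral aluminium intermediate, so the aldehyde appears only on work-up and is taken on at once to avoid epimerisation at the silyloxy carbon.

Step 7
Reactants: 11 hydroxy aldehyde
Product: 12 (1R,2S)-2-(TBSO)-3,3-dimethoxy-1-[4-(TBSO)phenyl]propan-1-ol
Conditions: HC(OMe)3, PPTS (cat.), MeOH, rt
Reagents that add atoms: trimethyl orthoformate, COC(OC)OC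
Why: Acid-catalysed acetalisation is driven by the orthoformate as water scavenger, and PPTS is too weak to cleave the silyl ethers or to ionise a benzylic alcohol flanked by inductively withdrawing oxygenated carbons.

Step 8
Reactants: 13 pyrogallol
Product: 14 2,2-di-tert-butyl-1,3,2-benzodioxasilol-4-ol
Conditions: t-Bu2Si(OTf)2 (1.0 equiv), 2,6-lutidine, DMF, 0 °C
Reagents that add atoms: di-tert-butylsilyl bis(trifluoromethanesulfonate), CC(C)(C)[Si](OS(=O)(=O)C(F)(F)F)(OS(=O)(=O)C(F)(F)F)C(C)(C)C
Why: Two adjacent hydroxyl groups of pyrogallol close a five-membered cyclic silylene with the bis-triflate, and because pyrogallol is symmetric a silicon shift to the third oxygen only regenerates 14, so the phenoxide formed later cannot scramble as it could with two separate silyl ethers.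

Step 9
Reactants: 12 hydroxy dimethyl acetal; 14 silylene-protected pyrogallol
Product: 15 4-{(1S,2S)-2-(TBSO)-3,3-dimethoxy-1-[4-(TBSO)phenyl]propoxy}-2,2-di-tert-butyl-1,3,2-benzodioxasilole (open-chain unit B dimethyl acetal)
Conditions: PPh3, DIAD, toluene, 0 °C → rt
Reagents that add atoms: none
Why: Mitsunobu etherification displaces the activated benzylic oxygen by SN2 with inversion (1R to 1S), which creates the anti O1'/O3' relation of a 2,3-trans flavan, and the acetal in place of a carbonyl group rules out β-elimination.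

Step 10
Reactants: 10 syn hydroxy Weinreb amide
Product: 16 (2S,3S)-3-(chloroacetoxy)-2-(TBSO)-N-methoxy-N-methyl-3-[4-(TBSO)phenyl]propanamide
Conditions: ClCH2CO2H, PPh3, DIAD, toluene, 0 °C → rt
Reagents that add atoms: chloroacetic acid, OC(=O)CCl
Why: Mitsunobu inversion with a strongly acidic carboxylic acid, the variant suited to hindered secondary alcohols, turns the syn into the anti series (3R to 3S) so that a second inversion can later deliver the 2,3-cis pattern.

Step 11
Reactants: 16 anti chloroacetate
Product: 17 (2S,3S)-2-(TBSO)-3-hydroxy-N-methoxy-N-methyl-3-[4-(TBSO)phenyl]propanamide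
Conditions: thiourea, 2,6-lutidine, EtOH–THF, 50 °C
Reagents that add atoms: none
Why: Thiourea displaces chloride and then cyclises onto the ester carbonyl, which frees the alcohol without ever forming an alkoxide, so the aryl silyl ether stays on and the neighbouring silyl group does not migrate.

Step 12
Reactants: 13 pyrogallol
Product: 18 2,2-diphenyl-1,3-benzodioxol-4-ol
Conditions: Ph2CCl2, neat, 170 °C
Reagents that add atoms: dichlorodiphenylmethane, ClC(Cl)(c1ccccc1)c1ccccc1
Why: Thermal ketalisation of two adjacent phenols by the gem-dichloride gives a cyclic ketal that cannot migrate, tolerates t-BuLi and is removable later by hydrogenolysis.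

Step 13
Reactants: 18 2,2-diphenyl-1,3-benzodioxol-4-ol
Product: 19 5-bromo-2,2-diphenyl-1,3-benzodioxol-4-ol
Conditions: Br2, t-BuNH2, toluene–CH2Cl2, −78 °C → rt
Reagents that add atoms: bromine, BrBr
Why: This is an ortho-selective phenol bromination by N-bromo-tert-butylamine made in the flask, which is guided by hydrogen bonding to the phenol and so goes to C5 next to the hydroxyl group instead of the para position C7.

Step 14
Reactants: 17 anti hydroxy Weinreb amide; 19 bromophenol
Product: 20 (2S,3R)-3-[(5-bromo-2,2-diphenyl-1,3-benzodioxol-4-yl)oxy]-2-(TBSO)-N-methoxy-N-methyl-3-[4-(TBSO)phenyl]propanamide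
Conditions: PPh3, DIAD, toluene (1 M), 0 °C → rt
Reagents that add atoms: none
Why: The second Mitsunobu reaction, again SN2 with inversion (3S to 3R), gives the syn O1/O3 relation of a 2,3-cis flavan, helped by the higher acidity of the ortho-bromophenol and by the tied-back ketal oxygen that keeps one flank of the nucleophile small.

Step 15
Reactants: 20 bromoaryl ether Weinreb amide
Product: 22 (2R,3S)-3-(TBSO)-2-[4-(TBSO)phenyl]-7,8-(diphenylmethylenedioxy)chroman-4-one (2,3-cis), via aryllithium 21 (not isolated)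
Conditions: t-BuLi (2.1 equiv), THF, −78 °C; AcOH, −78 °C
Reagents that add atoms: none
Why: Parham cyclisation: bromine–lithium exchange outruns attack of t-BuLi on the amide, the aryllithium 21 adds to the Weinreb amide in a six-membered closure that forms C4–C4a and pyran ring C of unit A, and the stable tetrahedral adduct releases the base-sensitive 2,3-cis ketone only on cold acidic quench.

Step 16
Reactants: 22 ketal-protected cis-chromanone
Product: 23 (2R,3S)-7,8-dihydroxy-3-(TBSO)-2-[4-(TBSO)phenyl]chroman-4-one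
Conditions: H2 (1 atm), 10% Pd/C, EtOAc, rt
Reagents that add atoms: none
Why: Hydrogenolysis of the doubly benzylic ketal carbon frees the catechol under neutral conditions that leave the silyl ethers, the conjugated ketone and the cyclic C2–O1 bond of a flavanone intact.

Step 17
Reactants: 23 catechol ketone
Product: 24 (2R,3S)-7,8-diacetoxy-3-(TBSO)-2-[4-(TBSO)phenyl]chroman-4-one
Conditions: Ac2O, pyridine, CH2Cl2, 0 °C
Reagents that add atoms: acetic anhydride, CC(=O)OC(C)=O
Why: Pyridine-mediated acetylation of the two phenols installs the electron-withdrawing groups that the key step needs on ring A of unit A, under conditions too weakly basic to epimerise C3.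

Step 18
Reactants: 24 diacetoxy cis-chromanone
Product: 25 (2R,3R,4R)-7,8-diacetoxy-3-(TBSO)-2-[4-(TBSO)phenyl]chroman-4-ol (all-cis protected unit A)
Conditions: NaBH4, CeCl3·7H2O, MeOH–THF, −78 → −40 °C
Reagents that add atoms: none
Why: Luche reduction: hydride attacks C4 axially from the face anti to the axial C3 silyloxy group (polar Felkin–Anh and steric control agree), which sets C4 as R with the hydroxyl group cis to O3, and the cold weakly acidic medium spares the aryl acetates and C3.

Step 19
Reactants: 15 open-chain unit B dimethyl acetal; 25 protected unit A alcohol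
Product: 27 mixed methyl acetal in which one methoxy group of 15 is replaced by the C4 oxygen of 25 (both acetal epimers; other centres unchanged), via collidinium triflate 26 (not isolated)
Conditions: 15 (2 equiv), TESOTf (2 equiv), 2,4,6-collidine (6 equiv), CH2Cl2, 0 °C; then 25 (1 equiv), 0 °C → rt
Reagents that add atoms: none
Why: Silyl triflate–collidine acetal exchange: TESOTf removes one methoxy group as TESOMe, collidine holds the cation as the weakly electrophilic salt 26, and this salt passes the methoxyalkyl group to the hydroxyl group of 25 under buffered conditions, so only the O–H bond of 25 is broken, C4 keeps its configuration, and the more accessible acetal is the component used in excess.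

Step 20
Reactants: 27 mixed methyl acetal
Product: 29 protected dimer (2R,3R,4R)-7,8-diacetoxy-3-(TBSO)-2-[4-(TBSO)phenyl]chroman-4-yl (2S,3R,4R)-3-(TBSO)-2-[4-(TBSO)phenyl]-7,8-(di-tert-butylsilylenedioxy)chroman-4-yl ether, via (E)-oxocarbenium ion 28 (not isolated)
Conditions: BF3·OEt2 (2 equiv), 2,6-di-tert-butyl-4-methylpyridine, 4 Å MS, CH2Cl2, −78 → −40 °C; Et3N quench
Reagents that add atoms: none
Why: BF3 binds the less hindered and more basic methoxy oxygen of 27 and expels it, giving the (E)-oxocarbenium ion 28 in which O4 stays bonded to both C4 and C4', so C4 cannot lose its configuration. The aryl ether ring then attacks C4' through C4a' (ortho to O1', para to O7') and rearomatises by giving its proton to the hindered pyridine, which is an intramolecular Friedel–Crafts alkylation by an acetal-derived oxocarbenium ion, the reaction type by which 3-aryloxypropanal acetals give 4-alkoxychromans. The closure forms C4'–C4a' and pyran ring C of unit B in a 6-exo-trig mode with respect to the C=O+ bond, whose oxygen ends outside the new ring, and the tether lets only C4a' reach the cation. C4' is set in a chair-like transition state with the C2' aryl and C3' silyloxy groups equatorial: the forming bond lies anti to the C3'–O bond (polar Felkin–Anh), which places the O+ substituent between O3' and C2', that is pseudoaxial and away from H5', and gives the 3',4'-cis (4'R) ether. The chemoselectivity needed is ionisation of methoxide only and attack by one ring only, and the substrate secures it because the two acetates on ring A of unit A make departure of a C4 cation from 28 costly and make that ring inert, whereas the silylenedioxy ring stays electron-rich. Low temperature, the proton scavenger and the amine quench should keep the new C4'–O bond from ionising again.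

Step 21
Reactants: 29 protected dimer
Product: 30 7,8-di-O-acetyl derivative of the target (all silicon groups removed)
Conditions: Et3N·3HF, Et3N, THF, rt → 40 °C
Reagents that add atoms: none
Why: Amine-buffered hydrogen fluoride cleaves the four TBS ethers and the silylene by fluoride attack at silicon close to neutral pH, so the acid-labile doubly benzylic ether, the acetates and all six stereocentres are left alone.

Step 22
Reactants: 30 diacetate
Product: 31 (2R,3R,4R)-4-{[(2S,3R,4R)-3,7,8-trihydroxy-2-(4-hydroxyphenyl)chroman-4-yl]oxy}-2-(4-hydroxyphenyl)chroman-3,7,8-triol (target)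
Conditions: NH4OAc, MeOH–H2O (4:1), rt, argon
Reagents that add atoms: none
Why: Ammonium acetate-catalysed solvolysis is selective for aryl acetates at neutral pH, which avoids acid ionisation of the C4–O–C4' ether as well as base-induced C2 epimerisation and air oxidation of the pyrogallol-type rings.

## Compound list

1 | 4-hydroxybenzaldehyde | O=Cc1ccc(O)cc1 | starting material
2 | 4-(TBSO)benzaldehyde | O=Cc1ccc(O[Si](C)(C)C(C)(C)C)cc1 | intermediate
3 | glycolic acid | OCC(O)=O | starting material
4 | tert-butyldimethylsilyl (TBSO)acetate | CC(C)(C)[Si](C)(C)OCC(=O)O[Si](C)(C)C(C)(C)C | intermediate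
5 | (S)-4-benzyl-1,3-oxazolidin-2-one | O=C1N[C@@H](Cc2ccccc2)CO1 | starting material
6 | (TBSO)acetyl chloride (not isolated) | CC(C)(C)[Si](C)(C)OCC(Cl)=O | intermediate
7 | (4S)-4-benzyl-3-[(TBSO)acetyl]-1,3-oxazolidin-2-one | CC(C)(C)[Si](C)(C)OCC(=O)N1[C@@H](Cc2ccccc2)COC1=O | intermediate
8 | (Z)-dibutylboron enolate of 7 (not isolated) | CCCCB(CCCC)O/C(=C\O[Si](C)(C)C(C)(C)C)N1[C@@H](Cc2ccccc2)COC1=O | intermediate
9 | syn aldol adduct (2S,3R; auxiliary 4S) | O=C([C@@H](O[Si](C)(C)C(C)(C)C)[C@H](O)c1ccc(O[Si](C)(C)C(C)(C)C)cc1)N1[C@@H](Cc2ccccc2)COC1=O | intermediate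
10 | (2S,3R) syn hydroxy Weinreb amide | CON(C)C(=O)[C@@H](O[Si](C)(C)C(C)(C)C)[C@H](O)c1ccc(O[Si](C)(C)C(C)(C)C)cc1 | intermediate
11 | (2S,3R) hydroxy aldehyde | O=C[C@@H](O[Si](C)(C)C(C)(C)C)[C@H](O)c1ccc(O[Si](C)(C)C(C)(C)C)cc1 | intermediate
12 | (1R,2S) hydroxy dimethyl acetal | COC(OC)[C@@H](O[Si](C)(C)C(C)(C)C)[C@H](O)c1ccc(O[Si](C)(C)C(C)(C)C)cc1 | intermediate
13 | pyrogallol | Oc1cccc(O)c1O | starting material
14 | 2,2-di-tert-butyl-1,3,2-benzodioxasilol-4-ol | Oc1cccc2O[Si](C(C)(C)C)(C(C)(C)C)Oc12 | intermediate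
15 | (1S,2S) open-chain unit B dimethyl acetal | COC(OC)[C@@H](O[Si](C)(C)C(C)(C)C)[C@@H](Oc1cccc2O[Si](C(C)(C)C)(C(C)(C)C)Oc12)c1ccc(O[Si](C)(C)C(C)(C)C)cc1 | intermediate
16 | (2S,3S) anti chloroacetate | CON(C)C(=O)[C@@H](O[Si](C)(C)C(C)(C)C)[C@@H](OC(=O)CCl)c1ccc(O[Si](C)(C)C(C)(C)C)cc1 | intermediate
17 | (2S,3S) anti hydroxy Weinreb amide | CON(C)C(=O)[C@@H](O[Si](C)(C)C(C)(C)C)[C@@H](O)c1ccc(O[Si](C)(C)C(C)(C)C)cc1 | intermediate
18 | 2,2-diphenyl-1,3-benzodioxol-4-ol | Oc1cccc2OC(c3ccccc3)(c3ccccc3)Oc12 | intermediate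
19 | 5-bromo-2,2-diphenyl-1,3-benzodioxol-4-ol | Oc1c(Br)ccc2OC(c3ccccc3)(c3ccccc3)Oc12 | intermediate
20 | (2S,3R) bromoaryl ether Weinreb amide | CON(C)C(=O)[C@@H](O[Si](C)(C)C(C)(C)C)[C@H](Oc1c(Br)ccc2OC(c3ccccc3)(c3ccccc3)Oc12)c1ccc(O[Si](C)(C)C(C)(C)C)cc1 | intermediate
21 | aryllithium from 20 (not isolated) | CON(C)C(=O)[C@@H](O[Si](C)(C)C(C)(C)C)[C@H](Oc1c([Li])ccc2OC(c3ccccc3)(c3ccccc3)Oc12)c1ccc(O[Si](C)(C)C(C)(C)C)cc1 | intermediate
22 | (2R,3S) 2,3-cis chroman-4-one, 7,8-diphenylmethylene ketal | CC(C)(C)[Si](C)(C)Oc1ccc([C@H]2Oc3c(ccc4OC(c5ccccc5)(c5ccccc5)Oc34)C(=O)[C@H]2O[Si](C)(C)C(C)(C)C)cc1 | intermediate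
23 | (2R,3S) 7,8-dihydroxy cis-chroman-4-one | CC(C)(C)[Si](C)(C)Oc1ccc([C@H]2Oc3c(ccc(O)c3O)C(=O)[C@H]2O[Si](C)(C)C(C)(C)C)cc1 | intermediate
24 | (2R,3S) 7,8-diacetoxy cis-chroman-4-one | CC(C)(C)[Si](C)(C)Oc1ccc([C@H]2Oc3c(ccc(OC(C)=O)c3OC(C)=O)C(=O)[C@H]2O[Si](C)(C)C(C)(C)C)cc1 | intermediate
25 | (2R,3R,4R) all-cis protected unit A alcohol | CC(C)(C)[Si](C)(C)Oc1ccc([C@H]2Oc3c(ccc(OC(C)=O)c3OC(C)=O)[C@@H](O)[C@H]2O[Si](C)(C)C(C)(C)C)cc1 | intermediate
26 | collidinium triflate from 15 (not isolated) | Cc1cc(C)[n+](C(OC)[C@@H](O[Si](C)(C)C(C)(C)C)[C@@H](Oc2cccc3O[Si](C(C)(C)C)(C(C)(C)C)Oc23)c2ccc(O[Si](C)(C)C(C)(C)C)cc2)c(C)c1.[O-]S(=O)(=O)C(F)(F)F | intermediate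
27 | mixed methyl acetal (key-step precursor, both acetal epimers) | CC(C)(C)[Si](C)(C)Oc1ccc([C@H]2Oc3c(ccc(OC(C)=O)c3OC(C)=O)[C@@H](OC(OC)[C@@H](O[Si](C)(C)C(C)(C)C)[C@@H](Oc3cccc4O[Si](C(C)(C)C)(C(C)(C)C)Oc34)c3ccc(O[Si](C)(C)C(C)(C)C)cc3)[C@H]2O[Si](C)(C)C(C)(C)C)cc1 | intermediate
28 | (E)-oxocarbenium methoxytrifluoroborate (not isolated) | CC(C)(C)[Si](C)(C)Oc1ccc([C@H]2Oc3c(ccc(OC(C)=O)c3OC(C)=O)[C@@H](/[O+]=C/[C@@H](O[Si](C)(C)C(C)(C)C)[C@@H](Oc3cccc4O[Si](C(C)(C)C)(C(C)(C)C)Oc34)c3ccc(O[Si](C)(C)C(C)(C)C)cc3)[C@H]2O[Si](C)(C)C(C)(C)C)cc1.CO[B-](F)(F)F | intermediate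
29 | protected dimer (key-step product) | CC(C)(C)[Si](C)(C)Oc1ccc([C@H]2Oc3c(ccc(OC(C)=O)c3OC(C)=O)[C@@H](O[C@@H]3c4ccc5O[Si](C(C)(C)C)(C(C)(C)C)Oc5c4O[C@@H](c4ccc(O[Si](C)(C)C(C)(C)C)cc4)[C@@H]3O[Si](C)(C)C(C)(C)C)[C@H]2O[Si](C)(C)C(C)(C)C)cc1 | intermediate
30 | 7,8-di-O-acetyl target | Oc1ccc([C@H]2Oc3c(ccc(OC(C)=O)c3OC(C)=O)[C@@H](O[C@@H]3c4ccc(O)c(O)c4O[C@@H](c4ccc(O)cc4)[C@@H]3O)[C@H]2O)cc1 | intermediate
31 | CNP0241481.1 | Oc1ccc([C@H]2Oc3c(ccc(O)c3O)[C@@H](O[C@@H]3c4ccc(O)c(O)c4O[C@@H](c4ccc(O)cc4)[C@@H]3O)[C@H]2O)cc1 | target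

## Step count and risks

Total step count: 22.
Longest linear sequence: 15 steps (3 → 4 → 7 → 9 → 10 → 16 → 17 → 20 → 22 → 23 → 24 → 25 → 27 → 29 → 30 → 31).

Steps most likely to fail:

**1. Step 20.**
- What may go wrong: BF3 may ionise the acetal on the wrong side, expelling the unit A alkoxide. The cation may shed unit A as a benzylic cation.
- BF3 may also attack the strained silylene or re-ionise the new C4'–O bond, and the facial selectivity at C4' may be poor.
- Fallback, from 27 back to 29: the cation is made by halide abstraction instead of Lewis acid ionisation.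
- Acyl chloride–acetal exchange (AcCl, catalytic Zn(OTf)2, CH2Cl2, 0 °C) acylates only the unhindered methoxy oxygen and turns 27 into the α-chloro ether F1.
- AgOTf with 2,6-di-tert-butyl-4-methylpyridine at −78 °C then removes chloride irreversibly as AgCl. The same ion closes onto C4a' in a medium that holds no Lewis acid able to reopen the product.

**2. Step 19.**
- What may go wrong: the methoxy-substituted cation in equilibrium with salt 26 may be captured by its own aryl ether ring before the hindered alcohol arrives (premature ring closure). Residual TESOTf may also silylate 25.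
- Fallback, from 12 and 25 back to 27: the acetal is assembled while the nucleophilic ring is still absent.
- With TESOTf and collidine, 12 is first capped as the triethylsilyl ether F2 and then converted into the collidinium triflate F3. Addition of 25 gives the silylated mixed acetal F4.
- Buffered HF·pyridine (THF, 0 °C) removes only the TES group to give the free carbinol F5.
- A Mitsunobu etherification of F5 with 14 (PPh3, DIAD) then installs the aryl ether with the same inversion as in step 9.

**3. Step 14.**
- What may go wrong: SN2 displacement by a phenol substituted at both ortho positions may be slow. This would allow β-elimination towards the unsaturated amide, or partial ionisation at the benzylic carbon with erosion of configuration.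
- Fallback, from 19 and 17 back to 22: the order of bond formation is reversed, so that C4–C4a is made first and O1–C2 is closed intramolecularly.
- Compound 19 is alkylated (allyl bromide, K2CO3, acetone) to the allyl ether F6, and n-BuLi at −78 °C gives the aryllithium F7. This adds to the lithium alkoxide of 17 to give the aryl ketone F8.
- Pd(PPh3)4 with morpholine removes the allyl group to give the ortho-hydroxyaryl ketone F9.
- An intramolecular Mitsunobu reaction (PPh3, DIAD) closes the pyran ring with inversion at C2 to the same 2,3-cis ketone 22.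

## Further compounds

F1 | step 20 | α-chloro ether from 27 (both epimers) | CC(C)(C)[Si](C)(C)Oc1ccc([C@H]2Oc3c(ccc(OC(C)=O)c3OC(C)=O)[C@@H](OC(Cl)[C@@H](O[Si](C)(C)C(C)(C)C)[C@@H](Oc3cccc4O[Si](C(C)(C)C)(C(C)(C)C)Oc34)c3ccc(O[Si](C)(C)C(C)(C)C)cc3)[C@H]2O[Si](C)(C)C(C)(C)C)cc1
F2 | step 19 | triethylsilyl ether of 12 | COC(OC)[C@@H](O[Si](C)(C)C(C)(C)C)[C@H](O[Si](CC)(CC)CC)c1ccc(O[Si](C)(C)C(C)(C)C)cc1
F3 | step 19 | collidinium triflate from F2 | Cc1cc(C)[n+](C(OC)[C@@H](O[Si](C)(C)C(C)(C)C)[C@H](O[Si](CC)(CC)CC)c2ccc(O[Si](C)(C)C(C)(C)C)cc2)c(C)c1.[O-]S(=O)(=O)C(F)(F)F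
F4 | step 19 | silylated mixed acetal of F2 and 25 | CC(C)(C)[Si](C)(C)Oc1ccc([C@H]2Oc3c(ccc(OC(C)=O)c3OC(C)=O)[C@@H](OC(OC)[C@@H](O[Si](C)(C)C(C)(C)C)[C@H](O[Si](CC)(CC)CC)c3ccc(O[Si](C)(C)C(C)(C)C)cc3)[C@H]2O[Si](C)(C)C(C)(C)C)cc1
F5 | step 19 | free carbinol of the mixed acetal | CC(C)(C)[Si](C)(C)Oc1ccc([C@H]2Oc3c(ccc(OC(C)=O)c3OC(C)=O)[C@@H](OC(OC)[C@@H](O[Si](C)(C)C(C)(C)C)[C@H](O)c3ccc(O[Si](C)(C)C(C)(C)C)cc3)[C@H]2O[Si](C)(C)C(C)(C)C)cc1
F6 | step 14 | 4-(allyloxy)-5-bromo-2,2-diphenyl-1,3-benzodioxole | C=CCOc1c(Br)ccc2OC(c3ccccc3)(c3ccccc3)Oc12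
F7 | step 14 | aryllithium from F6 | C=CCOc1c([Li])ccc2OC(c3ccccc3)(c3ccccc3)Oc12
F8 | step 14 | (2S,3S) aryl ketone with allyl ether | C=CCOc1c(ccc2OC(c3ccccc3)(c3ccccc3)Oc12)C(=O)[C@@H](O[Si](C)(C)C(C)(C)C)[C@@H](O)c1ccc(O[Si](C)(C)C(C)(C)C)cc1
F9 | step 14 | (2S,3S) ortho-hydroxyaryl ketone | Oc1c(ccc2OC(c3ccccc3)(c3ccccc3)Oc12)C(=O)[C@@H](O[Si](C)(C)C(C)(C)C)[C@@H](O)c1ccc(O[Si](C)(C)C(C)(C)C)cc1
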